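**Retrosynthetic overview**

1. Target ⇐ heptabenzyl ether (BCl3 debenzylation) ⇐ 1-benzylindan-1-ol (dehydration) ⇐ trans-2,3-diarylindan-1-one + benzyl Grignard reagent; the E-benzylidene is made last from a C1 ketone.
2. The C2 aryl group enters by enolate arylation (trans, thermodynamic); the C3 stereocentre comes from a CuH conjugate reduction of a 3-arylinden-1-one.
3. Key disconnection: the indenone ⇐ 2,4-bis(benzyloxy)iodobenzene + 2,4-bis(benzyloxy)cinnamic anhydride by a Pd/norbornene ortho-acylation/ipso-Heck annulation, which makes C7a–C1 and C3a–C3 and so closes the five-membered ring (C1, C2, C3, C3a, C7a) in one operation.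
4. Enabling feature: in the fused resorcinol ring C3a and C7a are neighbours, C3a is flanked by the oxygen-bearing C4 and C7a by C7–H. An iodide on C3a therefore has one blocked and one free ortho position; the free one (C7a) is meta to both oxygens, out of reach of Friedel–Crafts chemistry but open to the palladacycle.
5. Ring order: the four benzene rings are bought; the five-membered ring is the only ring formed (step 4).

Key step: step 4

Remark: all phenols are carried as benzyl ethers so that the one aryl methyl ether of the target survives the final deprotection; the enantiomer of the CuH catalyst in step 5 is chosen so that the 3S ketone forms.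

**Route**

Step 1
Reactants: 1 2,4-bis(benzyloxy)benzaldehyde; 2 malonic acid
Product: 4 (E)-3-[2,4-bis(benzyloxy)phenyl]prop-2-enoic acid, via benzylidenemalonic acid 3 (not isolated)
Conditions: 2 (2 equiv), pyridine, piperidine (cat.), 90 °C; aq. HCl
Reagents that add atoms: none
Why: Knoevenagel–Doebner condensation; the benzylidenemalonic acid decarboxylates in hot pyridine to the thermodynamically preferred E-cinnamic acid.

Step 2
Reactants: 4 (E)-3-[2,4-bis(benzyloxy)phenyl]prop-2-enoic acid (two molecules)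
Product: 5 (E,E)-3-[2,4-bis(benzyloxy)phenyl]prop-2-enoic anhydride
Conditions: DCC (0.5 equiv), CH2Cl2, 0 °C to rt; filtration
Reagents that add atoms: none
Why: Carbodiimide dehydration of a carboxylic acid (via the O-acylisourea) should give the symmetric anhydride, the acyl donor type used in palladium/norbornene ortho-acylations.

Step 3
Reactants: 6 1,3-bis(benzyloxy)benzene
Product: 7 2,4-bis(benzyloxy)-1-iodobenzene
Conditions: NIS (1.05 equiv), TFA (10 mol %), MeCN, 0 °C to rt
Reagents that add atoms: N-iodosuccinimide, O=C1CCC(=O)N1I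
Why: Electrophilic aromatic iodination; C4 is para to one benzyloxy group and ortho to the other, while C2 between the two oxygens is hindered, so the 4-iodide should form.

Step 4
Reactants: 7 2,4-bis(benzyloxy)-1-iodobenzene; 5 (E,E)-3-[2,4-bis(benzyloxy)phenyl]prop-2-enoic anhydride (1.5 equiv)
Product: 8 4,6-bis(benzyloxy)-3-[2,4-bis(benzyloxy)phenyl]-1H-inden-1-one
Conditions: Pd(OAc)2 (10 mol %), P(2-furyl)3 (25 mol %), norbornene (1.0 equiv), Cs2CO3 (2.5 equiv), toluene, 105 °C
Reagents that add atoms: none
Why: Palladium/norbornene (Catellani-type) ortho-acylation/ipso-Heck annulation: Pd(0) inserts into C3a–I of 7, norbornene carbopalladation and C–H palladation at the only free ortho position (C7a) give the aryl–norbornyl palladacycle, which is acylated by 5 (C7a–C1), expels norbornene once both ortho positions are filled, and the C3a–Pd species then adds across C2=C3 of the tethered enone before β-hydride elimination (after equilibration of the palladium enolate). The closest known reaction type is the Pd/norbornene indenone annulation of ortho-substituted aryl iodides with α,β-unsaturated carboxylic anhydrides. The five-membered ring closes as a formal [3+2] annulation, an intermolecular C–H acylation (C7a–C1) followed by a 5-endo-trig carbopalladation (C3a–C3). No stereocentre is formed because 8 is planar, so the step needs only site selectivity, and the substrate secures it: iodine marks C3a, the benzyloxy group on C4 blocks one ortho position, C7a–H is the only site left for the relay, and the same ortho substituent makes norbornene extrusion follow mono-acylation. Ring size fixes the enone β-carbon (C3) as the partner of C3a, so the 2,4-bis(benzyloxy)phenyl group should end up on C3 and the carbonyl group on C7a.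

Step 5
Reactants: 8 4,6-bis(benzyloxy)-3-[2,4-bis(benzyloxy)phenyl]-1H-inden-1-one
Product: 10 (3S)-4,6-bis(benzyloxy)-3-[2,4-bis(benzyloxy)phenyl]-2,3-dihydro-1H-inden-1-one, via silyl enol ether 9 (not isolated)
Conditions: Cu(OAc)2·H2O (3 mol %), DTBM-SEGPHOS (3.3 mol %, its enantiomer chosen for 10), (EtO)2MeSiH (1.5 equiv), toluene, 0 °C; then K2CO3 (cat.), MeOH, 0 °C
Reagents that add atoms: diethoxy(methyl)silane, CCO[SiH](C)OCC (its silyl group is carried by 9 and lost again on methanolysis)
Why: Copper hydride-catalysed asymmetric conjugate reduction of a β,β-disubstituted cyclic enone; the ligated Cu–H should deliver hydride to one face of C3 (catalyst control sets 3S), the enolate is held as silyl enol ether 9, which protects the ketone from over-reduction, and methanolysis releases 10.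

Step 6
Reactants: 10 (3S)-4,6-bis(benzyloxy)-3-[2,4-bis(benzyloxy)phenyl]-2,3-dihydro-1H-inden-1-one; 11 1,3-bis(benzyloxy)-5-bromobenzene
Product: 12 (2S,3S)-4,6-bis(benzyloxy)-2-[3,5-bis(benzyloxy)phenyl]-3-[2,4-bis(benzyloxy)phenyl]-2,3-dihydro-1H-inden-1-one (2,3-trans)
Conditions: Pd2(dba)3 (2.5 mol %), t-Bu3P·HBF4 (10 mol %), NaOtBu (2.2 equiv), toluene, 70 °C; aq. NH4Cl
Reagents that add atoms: none
Why: Palladium-catalysed enolate α-arylation (Buchwald–Hartwig type) at C2; this centre stays enolisable under the basic conditions and should settle trans to the C3 aryl group (2S, thermodynamic control by C3), while C3 itself is not acidic and is not touched.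

Step 7
Reactants: 12 (2S,3S)-2,3-diarylindan-1-one; 13 4-(benzyloxy)-3-methoxybenzyl chloride
Product: 15 (2S,3S)-1-[4-(benzyloxy)-3-methoxybenzyl]-4,6-bis(benzyloxy)-2-[3,5-bis(benzyloxy)phenyl]-3-[2,4-bis(benzyloxy)phenyl]-2,3-dihydro-1H-inden-1-ol (C1 epimers), via benzylmagnesium chloride 14 (not isolated)
Conditions: 13, Mg, THF, 0 °C; then 12, LaCl3·2LiCl (1.0 equiv), THF, −20 to 0 °C; aq. NH4Cl
Reagents that add atoms: magnesium, [Mg] (present only in 14)
Why: 1,2-Addition of a benzylic Grignard reagent to the ketone, with LaCl3·2LiCl to favour addition over enolisation of the α-aryl ketone; the configuration of the new carbinol centre is irrelevant because it is removed in step 8.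

Step 8
Reactants: 15 (2S,3S)-1-benzylindan-1-ol
Product: 16 (1E,2S,3S)-1-[4-(benzyloxy)-3-methoxybenzylidene]-4,6-bis(benzyloxy)-2-[3,5-bis(benzyloxy)phenyl]-3-[2,4-bis(benzyloxy)phenyl]-2,3-dihydro-1H-indene
Conditions: p-TsOH·H2O (10 mol %), toluene, rt, short reaction time
Reagents that add atoms: none
Why: Acid-catalysed E1 dehydration of the tertiary benzylic alcohol; loss of a benzylic CH2 proton should give the exocyclic styrene kinetically, with the aryl group turned away from the peri C7–H of the fused ring (E), as in dehydrations of related 1-benzylindan-1-ols, and C2 and C3 are not involved.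

Step 9
Reactants: 16 heptabenzyl ether
Product: 17 (1E,2S,3S)-2-(3,5-dihydroxyphenyl)-3-(2,4-dihydroxyphenyl)-1-(4-hydroxy-3-methoxybenzylidene)-2,3-dihydro-1H-indene-4,6-diol (target)
Conditions: BCl3 (14 equiv), C6HMe5 (21 equiv), CH2Cl2, −78 °C; then MeOH, aqueous work-up
Reagents that add atoms: none
Why: Lewis acid debenzylation with BCl3 and pentamethylbenzene as a non-basic benzyl cation scavenger should cleave all seven aryl benzyl ethers at low temperature while the aryl methyl ether and the acid-sensitive exocyclic alkene survive.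

**Compound list**

1 | 2,4-bis(benzyloxy)benzaldehyde | O=Cc1ccc(OCc2ccccc2)cc1OCc1ccccc1 | starting material
2 | malonic acid | OC(=O)CC(=O)O | starting material
3 | 2-[2,4-bis(benzyloxy)benzylidene]malonic acid (formed in the flask) | OC(=O)C(=Cc1ccc(OCc2ccccc2)cc1OCc1ccccc1)C(=O)O | intermediate
4 | (E)-3-[2,4-bis(benzyloxy)phenyl]prop-2-enoic acid | OC(=O)/C=C/c1ccc(OCc2ccccc2)cc1OCc1ccccc1 | intermediate
5 | (E,E)-3-[2,4-bis(benzyloxy)phenyl]prop-2-enoic anhydride | O=C(/C=C/c1ccc(OCc2ccccc2)cc1OCc1ccccc1)OC(=O)/C=C/c1ccc(OCc2ccccc2)cc1OCc1ccccc1 | intermediate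
6 | 1,3-bis(benzyloxy)benzene | c1cc(OCc2ccccc2)cc(OCc2ccccc2)c1 | starting material
7 | 2,4-bis(benzyloxy)-1-iodobenzene | Ic1ccc(OCc2ccccc2)cc1OCc1ccccc1 | intermediate
8 | 4,6-bis(benzyloxy)-3-[2,4-bis(benzyloxy)phenyl]-1H-inden-1-one | O=C1C=C(c2ccc(OCc3ccccc3)cc2OCc2ccccc2)c2c1cc(OCc1ccccc1)cc2OCc1ccccc1 | intermediate
9 | diethoxy(methyl)silyl enol ether of 10 (O-silylated C1=C2 enolate, C3 S; formed in the flask) | CCO[Si](C)(OCC)OC1=C[C@@H](c2ccc(OCc3ccccc3)cc2OCc2ccccc2)c2c1cc(OCc1ccccc1)cc2OCc1ccccc1 | intermediate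
10 | (3S)-4,6-bis(benzyloxy)-3-[2,4-bis(benzyloxy)phenyl]-2,3-dihydro-1H-inden-1-one | O=C1C[C@@H](c2ccc(OCc3ccccc3)cc2OCc2ccccc2)c2c1cc(OCc1ccccc1)cc2OCc1ccccc1 | intermediate
11 | 1,3-bis(benzyloxy)-5-bromobenzene | Brc1cc(OCc2ccccc2)cc(OCc2ccccc2)c1 | starting material
12 | (2S,3S)-4,6-bis(benzyloxy)-2-[3,5-bis(benzyloxy)phenyl]-3-[2,4-bis(benzyloxy)phenyl]-2,3-dihydro-1H-inden-1-one (trans) | O=C1[C@H](c2cc(OCc3ccccc3)cc(OCc3ccccc3)c2)[C@@H](c2ccc(OCc3ccccc3)cc2OCc2ccccc2)c2c1cc(OCc1ccccc1)cc2OCc1ccccc1 | intermediate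
13 | 4-(benzyloxy)-3-methoxybenzyl chloride | ClCc1ccc(OCc2ccccc2)c(OC)c1 | starting material
14 | [4-(benzyloxy)-3-methoxybenzyl]magnesium chloride (formed in the flask) | Cl[Mg]Cc1ccc(OCc2ccccc2)c(OC)c1 | intermediate
15 | (2S,3S)-1-[4-(benzyloxy)-3-methoxybenzyl]-4,6-bis(benzyloxy)-2-[3,5-bis(benzyloxy)phenyl]-3-[2,4-bis(benzyloxy)phenyl]-2,3-dihydro-1H-inden-1-ol (both C1 epimers) | OC1(Cc2ccc(OCc3ccccc3)c(OC)c2)[C@H](c2cc(OCc3ccccc3)cc(OCc3ccccc3)c2)[C@@H](c2ccc(OCc3ccccc3)cc2OCc2ccccc2)c2c1cc(OCc1ccccc1)cc2OCc1ccccc1 | intermediate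
16 | (1E,2S,3S)-1-[4-(benzyloxy)-3-methoxybenzylidene]-4,6-bis(benzyloxy)-2-[3,5-bis(benzyloxy)phenyl]-3-[2,4-bis(benzyloxy)phenyl]-2,3-dihydro-1H-indene | COc1cc(/C=C2/c3cc(OCc4ccccc4)cc(OCc4ccccc4)c3[C@H](c3ccc(OCc4ccccc4)cc3OCc3ccccc3)[C@H]2c2cc(OCc3ccccc3)cc(OCc3ccccc3)c2)ccc1OCc1ccccc1 | intermediate
17 | (1E,2S,3S)-2-(3,5-dihydroxyphenyl)-3-(2,4-dihydroxyphenyl)-1-(4-hydroxy-3-methoxybenzylidene)-2,3-dihydro-1H-indene-4,6-diol | COc1cc(/C=C2/c3cc(O)cc(O)c3[C@H](c3ccc(O)cc3O)[C@H]2c2cc(O)cc(O)c2)ccc1O | target

**Step count and risks**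

Total step count: 9. Longest linear sequence: 8 steps (steps 1, 2, 4, 5, 6, 7, 8, 9; step 3 is a one-step branch).

Three steps most likely to fail:

Step 4. The aryl–palladium species may be intercepted before the norbornene relay is complete, by direct Heck coupling with the enone of 5 or by C–H arylation of the neighbouring O-benzyl ring, and acyl transfer from the conjugated anhydride may be slow. The fallback sets out from 1 and closes the ring through C3a–C3 alone. Commercially available 1-[3,5-bis(benzyloxy)phenyl]ethan-1-one is brominated in the ring (NBS, MeCN) to 1-[3,5-bis(benzyloxy)-2-bromophenyl]ethan-1-one F1. Claisen–Schmidt condensation of F1 with 1 (Ba(OH)2, EtOH/THF) should give the bromochalcone (E)-1-[3,5-bis(benzyloxy)-2-bromophenyl]-3-[2,4-bis(benzyloxy)phenyl]prop-2-en-1-one F2. A palladium-catalysed asymmetric reductive Heck cyclisation of F2 (Pd(dba)2, (R)-3,5-Xyl-MeO-BIPHEP, Cy2NMe, benzoic acid, ethylene glycol/DMA, 100 °C) then forms the ring and sets C3 at once. The route is rejoined at 10, and steps 2 to 5 fall away.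

Step 5. Hydride transfer to the hindered C3, which lies between the C4 benzyloxy group and an ortho-substituted aryl group, may be slow or poorly face-selective, and 1,2-reduction of the carbonyl group may compete. The fallback sets out from 8. Corey–Bakshi–Shibata reduction ((R)-Me-CBS, BH3·SMe2, THF, −20 °C; the antipode if the sense proves opposite) should give the indenol (1S)-4,6-bis(benzyloxy)-3-[2,4-bis(benzyloxy)phenyl]-1H-inden-1-ol F3. A base-mediated suprafacial 1,3-hydrogen shift (DABCO, Et3N, THF, 60 °C) then carries the C1 configuration over to C3 and returns to the route at 10.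

Step 8. The tertiary cation may lose the C2 proton instead of a benzylic proton, which would give the endocyclic alkene and erase the C2 stereocentre, or the exocyclic alkene may isomerise under the acid. The fallback sets out from 12. Methylenation with the Petasis reagent (Cp2TiMe2, toluene, 65 °C), which tolerates the enolisable ketone, should give (2S,3S)-4,6-bis(benzyloxy)-2-[3,5-bis(benzyloxy)phenyl]-3-[2,4-bis(benzyloxy)phenyl]-1-methylidene-2,3-dihydro-1H-indene F4. An oxidative Heck arylation of the exocyclic methylene group with [4-(benzyloxy)-3-methoxyphenyl]boronic acid (Pd(OAc)2, benzoquinone, DMF, 40 °C) should place the aryl group trans to the fused ring and rejoin the route at 16. Steps 7 and 8 are then not needed.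

**Further compounds**

F1 | step 4 | 1-[3,5-bis(benzyloxy)-2-bromophenyl]ethan-1-one | CC(=O)c1cc(OCc2ccccc2)cc(OCc2ccccc2)c1Br
F2 | step 4 | (E)-1-[3,5-bis(benzyloxy)-2-bromophenyl]-3-[2,4-bis(benzyloxy)phenyl]prop-2-en-1-one | O=C(/C=C/c1ccc(OCc2ccccc2)cc1OCc1ccccc1)c1cc(OCc2ccccc2)cc(OCc2ccccc2)c1Br
F3 | step 5 | (1S)-4,6-bis(benzyloxy)-3-[2,4-bis(benzyloxy)phenyl]-1H-inden-1-ol | O[C@H]1C=C(c2ccc(OCc3ccccc3)cc2OCc2ccccc2)c2c1cc(OCc1ccccc1)cc2OCc1ccccc1
F4 | step 8 | (2S,3S)-4,6-bis(benzyloxy)-2-[3,5-bis(benzyloxy)phenyl]-3-[2,4-bis(benzyloxy)phenyl]-1-methylidene-2,3-dihydro-1H-indene | C=C1[C@H](c2cc(OCc3ccccc3)cc(OCc3ccccc3)c2)[C@@H](c2ccc(OCc3ccccc3)cc2OCc2ccccc2)c2c1cc(OCc1ccccc1)cc2OCc1ccccc1
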